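Ring B of the 2,3-dihydro-1,4-benzodioxine is opened at the aryl–oxygen bond C8a–O1 instead of the benzylic bond O1–C2, which the para-oxygenated ring C would let ionise and scramble. The key step exploits the fact that O1 sits on an sp2 carbon of ring A ortho to O4. A palladium-catalysed intramolecular etherification joins the C2 alkoxide to a brominated C8a, closes ring B and leaves both C(sp3)–O bonds untouched, so a threo (1R,2R) alcohol becomes the trans (2R,3R) ring. The precursor is a lactate-derived 1-aryl-2-aryloxypropan-1-ol with bromine on ring A next to the ether oxygen and the ring C phenol capped as a triisopropylsilyl ether.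

Key step: step 7

Remark on numbering: benzodioxine numbering is used (O1, C2 bearing ring C, C3 bearing methyl, O4, C4a, C5 methoxy, C7 propenyl, C8a); ring A is the fused benzene ring, ring B the dioxane ring, ring C the 4-hydroxy-3,5-dimethoxyphenyl ring.

Remark on the structures: both stereocentres of the target are R (trans); the open-chain alcohol must be (1R,2R), which is threo, and ethyl (S)-lactate supplies C3 after one inversion. No structure needed correction.

Remark on the chemistry: the ring C nucleophile is used as its Grignard reagent, because an aryllithium could undergo halogen–metal exchange with the ring A bromide.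

Step 1
Reactants: 1 5-bromovanillin; 2 ethyl (S)-lactate
Product: 3 ethyl (2R)-2-(2-bromo-4-formyl-6-methoxyphenoxy)propanoate
Conditions: PPh3, DIAD, THF, 0 °C → rt
Reagents that add atoms: none
Why: Mitsunobu etherification, in which the acidic phenol of 1 (para-formyl, ortho-bromo) attacks the phosphonium-activated lactate carbon by SN2 with inversion, so the (S) centre of 2 becomes the (R) centre destined for C3.

Step 2
Reactants: 3 ethyl (2R)-2-(2-bromo-4-formyl-6-methoxyphenoxy)propanoate
Product: 4 ethyl (2R)-2-[2-bromo-6-methoxy-4-((E)-prop-1-enyl)phenoxy]propanoate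
Conditions: CrCl2, CH3CHI2, THF, rt
Reagents that add atoms: 1,1-diiodoethane, CC(I)I
Why: Takai–Utimoto alkylidenation, in which divalent chromium turns 1,1-diiodoethane into a geminal dichromium reagent that adds to the aldehyde and eliminates to the (E)-alkene under neutral conditions, so the ester, the aryl bromide and the base-sensitive α-aryloxy stereocentre should be untouched.

Step 3
Reactants: 4 ethyl (2R)-2-[2-bromo-6-methoxy-4-((E)-prop-1-enyl)phenoxy]propanoate
Product: 5 (2R)-2-[2-bromo-6-methoxy-4-((E)-prop-1-enyl)phenoxy]-N-methoxy-N-methylpropanamide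
Conditions: MeNHOMe·HCl, iPrMgCl, THF, −20 °C
Reagents that add atoms: N,O-dimethylhydroxylamine hydrochloride, CNOC.Cl
Why: Weinreb amide formation from an ester with the chloromagnesium amide made in the flask, where acyl substitution at low temperature should be faster than enolisation so that the (R) centre is kept, and the electron-rich aryl bromide does not exchange with iPrMgCl at this temperature.

Step 4
Reactants: 6 4-bromo-2,6-dimethoxyphenol
Product: 7 (4-bromo-2,6-dimethoxyphenoxy)triisopropylsilane
Conditions: TIPSOTf, 2,6-lutidine, CH2Cl2, 0 °C → rt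
Reagents that add atoms: triisopropylsilyl trifluoromethanesulfonate, CC(C)[Si](OS(=O)(=O)C(F)(F)F)(C(C)C)C(C)C
Why: Silylation of a phenol, in which the reactive silyl triflate caps the hindered 2,6-dimethoxyphenol as a bulky silyl ether that should survive magnesium insertion, hydride and carbonate base and can be removed by fluoride at the end.

Step 5
Reactants: 7 (4-bromo-2,6-dimethoxyphenoxy)triisopropylsilane; 5 (2R)-2-[2-bromo-6-methoxy-4-((E)-prop-1-enyl)phenoxy]-N-methoxy-N-methylpropanamide
Product: 10 (2R)-2-[2-bromo-6-methoxy-4-((E)-prop-1-enyl)phenoxy]-1-[3,5-dimethoxy-4-(triisopropylsilyloxy)phenyl]propan-1-one, via arylmagnesium bromide 8 (not isolated), via tetrahedral magnesium adduct 9 (not isolated)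
Conditions: Mg, THF, reflux; then 5, THF, 0 °C; aq NH4Cl
Reagents that add atoms: none
Why: Grignard formation followed by Weinreb ketone synthesis, in which 8 adds once to the amide to give the chelated adduct 9 that collapses to the ketone only on aqueous work-up, so over-addition and α-epimerisation should be avoided while the ring A bromide and the propenyl group are inert to an arylmagnesium reagent.

Step 6
Reactants: 10 (2R)-2-[2-bromo-6-methoxy-4-((E)-prop-1-enyl)phenoxy]-1-[3,5-dimethoxy-4-(triisopropylsilyloxy)phenyl]propan-1-one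
Product: 11 (1R,2R)-2-[2-bromo-6-methoxy-4-((E)-prop-1-enyl)phenoxy]-1-[3,5-dimethoxy-4-(triisopropylsilyloxy)phenyl]propan-1-ol
Conditions: LiBH(s-Bu)3 (L-Selectride), THF, −78 °C; aq NH4Cl
Reagents that add atoms: none
Why: Felkin–Anh controlled ketone reduction, in which the bulky, poorly chelating hydride approaches anti to the C2 aryloxy group and past the C2 hydrogen instead of the methyl group, so the new carbinol centre should be (1R) and the alcohol threo, while the (2R) centre is not disturbed at −78 °C.

Step 7
Reactants: 11 (1R,2R)-2-[2-bromo-6-methoxy-4-((E)-prop-1-enyl)phenoxy]-1-[3,5-dimethoxy-4-(triisopropylsilyloxy)phenyl]propan-1-ol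
Product: 12 triisopropyl{4-[(2R,3R)-5-methoxy-3-methyl-7-((E)-prop-1-enyl)-2,3-dihydro-1,4-benzodioxin-2-yl]-2,6-dimethoxyphenoxy}silane
Conditions: Pd(OAc)2 (5 mol %), 2-(di-tert-butylphosphino)-1,1'-binaphthyl (7 mol %), Cs2CO3, toluene, 70 °C
Reagents that add atoms: none
Why: Zerovalent palladium, formed from Pd(OAc)2 and the bulky di-tert-butyl(binaphthyl)phosphine, inserts into the C8a–Br bond of ring A, Cs2CO3 turns the C1 hydroxyl into an alkoxide bound to the metal in a seven-membered oxapalladacycle, and C–O reductive elimination releases 12. The closest known reaction type is the intramolecular Buchwald–Hartwig etherification of 2-(2-bromophenoxy)alkanols with secondary hydroxyl groups to 1,4-benzodioxanes. The six-membered ring B is closed in a 6-exo sense at the aromatic carbon, with bromide leaving outside the new ring. No stereocentre is formed, and since neither C(sp3)–O bond is broken the (1R,2R) alcohol maps with retention onto the trans (2R,3R) ring. The step needs reductive elimination to outrun β-hydride elimination from the secondary benzylic alkoxide and intermolecular Heck coupling at the propenyl group; the bulky electron-rich ligand, the intramolecular delivery of the alkoxide and the low Heck reactivity of a 1,2-disubstituted styrene should secure this.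

Step 8
Reactants: 12 triisopropyl{4-[(2R,3R)-5-methoxy-3-methyl-7-((E)-prop-1-enyl)-2,3-dihydro-1,4-benzodioxin-2-yl]-2,6-dimethoxyphenoxy}silane
Product: 13 4-[(2R,3R)-5-methoxy-3-methyl-7-((E)-prop-1-enyl)-2,3-dihydro-1,4-benzodioxin-2-yl]-2,6-dimethoxyphenol
Conditions: Bu4NF, AcOH, THF, 0 °C
Reagents that add atoms: none
Why: Fluoride-mediated cleavage of an aryl silyl ether, driven by the strong Si–F bond, where the AcOH buffer protonates the phenoxide at once so that no quinone methide should open the para-benzylic O1–C2 bond or disturb either stereocentre.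

Compound list
1 | 5-bromovanillin (3-bromo-4-hydroxy-5-methoxybenzaldehyde) | COc1cc(C=O)cc(Br)c1O | starting material
2 | ethyl (S)-lactate | CCOC(=O)[C@H](C)O | starting material
3 | ethyl (2R)-2-(2-bromo-4-formyl-6-methoxyphenoxy)propanoate | CCOC(=O)[C@@H](C)Oc1c(Br)cc(C=O)cc1OC | intermediate
4 | ethyl (2R)-2-[2-bromo-6-methoxy-4-((E)-prop-1-enyl)phenoxy]propanoate | C/C=C/c1cc(Br)c(O[C@H](C)C(=O)OCC)c(OC)c1 | intermediate
5 | (2R)-2-[2-bromo-6-methoxy-4-((E)-prop-1-enyl)phenoxy]-N-methoxy-N-methylpropanamide | C/C=C/c1cc(Br)c(O[C@H](C)C(=O)N(C)OC)c(OC)c1 | intermediate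
6 | 4-bromo-2,6-dimethoxyphenol | COc1cc(Br)cc(OC)c1O | starting material
7 | (4-bromo-2,6-dimethoxyphenoxy)triisopropylsilane | COc1cc(Br)cc(OC)c1O[Si](C(C)C)(C(C)C)C(C)C | intermediate
8 | [3,5-dimethoxy-4-(triisopropylsilyloxy)phenyl]magnesium bromide (formed in the flask, not isolated) | COc1cc([Mg]Br)cc(OC)c1O[Si](C(C)C)(C(C)C)C(C)C | intermediate
9 | bromomagnesium alkoxide of the tetrahedral adduct of 8 and 5, (2R)-configured at the aryloxy carbon, hemiaminal carbon undefined (not isolated) | C/C=C/c1cc(Br)c(O[C@H](C)C(O[Mg]Br)(N(C)OC)c2cc(OC)c(O[Si](C(C)C)(C(C)C)C(C)C)c(OC)c2)c(OC)c1 | intermediate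
10 | (2R)-2-[2-bromo-6-methoxy-4-((E)-prop-1-enyl)phenoxy]-1-[3,5-dimethoxy-4-(triisopropylsilyloxy)phenyl]propan-1-one | C/C=C/c1cc(Br)c(O[C@H](C)C(=O)c2cc(OC)c(O[Si](C(C)C)(C(C)C)C(C)C)c(OC)c2)c(OC)c1 | intermediate
11 | (1R,2R)-2-[2-bromo-6-methoxy-4-((E)-prop-1-enyl)phenoxy]-1-[3,5-dimethoxy-4-(triisopropylsilyloxy)phenyl]propan-1-ol (threo; key-step precursor) | C/C=C/c1cc(Br)c(O[C@H](C)[C@H](O)c2cc(OC)c(O[Si](C(C)C)(C(C)C)C(C)C)c(OC)c2)c(OC)c1 | intermediate
12 | triisopropyl{4-[(2R,3R)-5-methoxy-3-methyl-7-((E)-prop-1-enyl)-2,3-dihydro-1,4-benzodioxin-2-yl]-2,6-dimethoxyphenoxy}silane (trans; key-step product) | C/C=C/c1cc(OC)c2c(c1)O[C@H](c1cc(OC)c(O[Si](C(C)C)(C(C)C)C(C)C)c(OC)c1)[C@@H](C)O2 | intermediate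
13 | 4-[(2R,3R)-5-methoxy-3-methyl-7-((E)-prop-1-enyl)-2,3-dihydro-1,4-benzodioxin-2-yl]-2,6-dimethoxyphenol | C/C=C/c1cc(OC)c2c(c1)O[C@H](c1cc(OC)c(O)c(OC)c1)[C@@H](C)O2 | target

Total step count: 8
Longest linear sequence: 7 steps (steps 1, 2, 3, 5, 6, 7, 8)

Steps most likely to fail

Step 7. β-Hydride elimination from the aryl palladium alkoxide may outpace C–O reductive elimination, oxidising the carbinol and removing the bromine, or the arylpalladium species may be diverted into Heck coupling with the propenyl group of a second molecule. The fallback closes ring B at the other terminus of O1 by ionisation instead of metal-mediated C–O formation. Setting out from 11, Miyaura borylation (B2pin2, PdCl2(dppf), KOAc, 1,4-dioxane, 80 °C; this weak base forms no alkoxide) should give (1R,2R)-1-[3,5-dimethoxy-4-(triisopropylsilyloxy)phenyl]-2-[2-methoxy-4-((E)-prop-1-enyl)-6-(4,4,5,5-tetramethyl-1,3,2-dioxaborolan-2-yl)phenoxy]propan-1-ol F1. Oxidation of the C–B bond with NaBO3·4H2O in THF/H2O at rt should give 2-{[(1R,2R)-1-[3,5-dimethoxy-4-(triisopropylsilyloxy)phenyl]-1-hydroxypropan-2-yl]oxy}-3-methoxy-5-[(E)-prop-1-enyl]phenol F2. Catalytic camphorsulfonic acid in CH2Cl2 at 0 °C should ionise the para-silyloxybenzylic alcohol and let the new C8a phenol capture the cation. C3 is untouched and the diequatorial trans ring is the thermodynamically preferred outcome, so the route is rejoined at 12.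

Step 6. Facial selectivity may be poor if lithium chelation between the carbonyl and ether oxygens competes with the Felkin–Anh mode, or the α-aryloxy ketone may epimerise before it is reduced. The fallback replaces substrate control by catalyst control. Setting out from 10, a Corey–Bakshi–Shibata reduction with (R)-2-methyl-CBS-oxazaborolidine and catecholborane in toluene at −78 °C should deliver hydride to the face that gives the (1R) carbinol, the aryl ring acting as the large substituent and the propenyl group being spared by catecholborane. It comes back to the route at 11, and no new compound arises on this way (F0).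

Step 2. The E/Z selectivity of the chromium ethylidenation may erode with an aromatic aldehyde, and conversion may stall on the electron-rich substrate. The fallback makes the alkene before the stereocentre exists and corrects its geometry by equilibration. Setting out from 1, Wittig reaction with ethylidenetriphenylphosphorane (EtPPh3Br, excess KOtBu to carry the phenoxide, THF, 0 °C → rt) should give 2-bromo-6-methoxy-4-[(Z)-prop-1-enyl]phenol F3 as the main isomer of a Z/E mixture. PdCl2(MeCN)2 (cat.) in CH2Cl2 at rt should equilibrate it to 2-bromo-6-methoxy-4-[(E)-prop-1-enyl]phenol F4. Mitsunobu reaction of this phenol with 2 (PPh3, DIAD, THF, 0 °C → rt) comes back to the route at 4.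

Further compounds
F1 | step 7 | (1R,2R)-1-[3,5-dimethoxy-4-(triisopropylsilyloxy)phenyl]-2-[2-methoxy-4-((E)-prop-1-enyl)-6-(4,4,5,5-tetramethyl-1,3,2-dioxaborolan-2-yl)phenoxy]propan-1-ol | C/C=C/c1cc(B3OC(C)(C)C(C)(C)O3)c(O[C@H](C)[C@H](O)c2cc(OC)c(O[Si](C(C)C)(C(C)C)C(C)C)c(OC)c2)c(OC)c1
F2 | step 7 | 2-{[(1R,2R)-1-[3,5-dimethoxy-4-(triisopropylsilyloxy)phenyl]-1-hydroxypropan-2-yl]oxy}-3-methoxy-5-[(E)-prop-1-enyl]phenol | C/C=C/c1cc(O)c(O[C@H](C)[C@H](O)c2cc(OC)c(O[Si](C(C)C)(C(C)C)C(C)C)c(OC)c2)c(OC)c1
F0 | step 6 | none | none
F3 | step 2 | 2-bromo-6-methoxy-4-[(Z)-prop-1-enyl]phenol (main isomer of the Z/E mixture) | C/C=C\c1cc(Br)c(O)c(OC)c1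
F4 | step 2 | 2-bromo-6-methoxy-4-[(E)-prop-1-enyl]phenol | C/C=C/c1cc(Br)c(O)c(OC)c1
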